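**Retrosynthetic overview**

- The route rests on ring A: a benzene ring fused to the pyranone along C4a–C8a, with O1 on C8a and the free hydroxyl on C7 (meta to O1, para to C4a). A 1-methoxy-3-silyloxybutadiene lays exactly this pattern onto a C4a=C8a enone.
- Ring A is therefore cut at C4a–C5 and C8–C8a, giving a (2S)-2-aryl-5-(phenylsulfinyl)-2,3-dihydro-4H-pyran-4-one and trans-1-methoxy-3-(trimethylsilyloxy)buta-1,3-diene. The forward reaction is a Diels–Alder reaction followed by loss of methanol and benzenesulfenic acid.
- The sulfoxide comes from the sulfide, the sulfide from the 5-iodide by copper-catalysed C–S coupling, and the iodide from the parent dihydropyranone by α-iodination.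
- The dihydropyranone (ring C, carrying C2) comes from a catalytic asymmetric hetero-Diels–Alder reaction of 4-geranyloxybenzaldehyde with the same diene; the aldehyde comes from 4-hydroxybenzaldehyde and geranyl bromide.
- Ring order: aryl ring B is bought, ring C is made in step 2, ring A in step 6. The geranyl ether is in place from step 1, so no phenol protecting group is needed.

Key step: step 6

Assumption: the (S)-BINOL–Ti(OiPr)4 catalyst is taken to direct the diene to the aldehyde face that gives the 2S product, by analogy with its sense in additions to benzaldehyde; if the dihydropyranone proves to be 2R, (R)-BINOL is used and nothing else changes.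

"Geranyl" below means (2E)-3,7-dimethylocta-2,6-dien-1-yl.

**Step 1**
Reactants: 1 4-hydroxybenzaldehyde; 2 geranyl bromide [(2E)-1-bromo-3,7-dimethylocta-2,6-diene]
Product: 3 4-(geranyloxy)benzaldehyde
Conditions: K2CO3 (1.5 equiv), DMF, rt
Reagents that add atoms: none
Why: Williamson etherification, an SN2 displacement of the primary allylic bromide by the phenoxide, which should leave the aldehyde and the (E)-alkene geometry untouched.

**Step 2**
Reactants: 3 4-(geranyloxy)benzaldehyde; 4 trans-1-methoxy-3-(trimethylsilyloxy)buta-1,3-diene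
Product: 6 (2S)-2-[4-(geranyloxy)phenyl]-2,3-dihydro-4H-pyran-4-one, via silyl aldol adduct 5 (not isolated)
Conditions: Ti(OiPr)4 (10 mol%), (S)-BINOL (20 mol%), 4 Å MS, Et2O, −20 °C; then TFA (5 mol%), CH2Cl2, 0 °C
Reagents that add atoms: none
Why: Catalytic asymmetric hetero-Diels–Alder reaction of the Mukaiyama-aldol type (Keck conditions), in which the BINOL–titanium Lewis acid binds the aldehyde and exposes one carbonyl face to the CH2 terminus of the diene, setting C2 as S, and a brief catalytic acid treatment closes ring C by oxa-Michael addition and loss of methanol without breaking the C2–O bond.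

**Step 3**
Reactants: 6 (2S)-2-[4-(geranyloxy)phenyl]-2,3-dihydro-4H-pyran-4-one
Product: 7 (2S)-2-[4-(geranyloxy)phenyl]-5-iodo-2,3-dihydro-4H-pyran-4-one
Conditions: I2 (1.5 equiv), pyridine/CH2Cl2, 0 °C→rt, dark
Reagents that add atoms: iodine, II
Why: Johnson-type α-iodination of an enone, in which C5 is the nucleophilic carbon of the enol ether and pyridine removes the proton to restore the vinylogous ester, while iodine should add only reversibly to the isolated trisubstituted alkenes.

**Step 4**
Reactants: 7 (2S)-2-[4-(geranyloxy)phenyl]-5-iodo-2,3-dihydro-4H-pyran-4-one; 8 thiophenol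
Product: 9 (2S)-2-[4-(geranyloxy)phenyl]-5-(phenylsulfanyl)-2,3-dihydro-4H-pyran-4-one
Conditions: CuI (10 mol%), 1,10-phenanthroline (20 mol%), K3PO4 (1.5 equiv), PhMe (degassed), 70 °C
Reagents that add atoms: none
Why: Ullmann-type copper-catalysed C(sp2)–S coupling of a vinyl iodide with a thiol, for which the electron-poor α-iodoenone should be reactive enough to allow a weak heterogeneous base and a moderate temperature that spare C2.

**Step 5**
Reactants: 9 (2S)-2-[4-(geranyloxy)phenyl]-5-(phenylsulfanyl)-2,3-dihydro-4H-pyran-4-one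
Product: 10 (2S)-2-[4-(geranyloxy)phenyl]-5-(phenylsulfinyl)-2,3-dihydro-4H-pyran-4-one (both configurations at sulfur)
Conditions: NaIO4 (1.1 equiv), MeOH/THF/H2O, 0 °C→rt
Reagents that add atoms: sodium periodate, [Na+].[O-]I(=O)(=O)=O
Why: Periodate oxidation of a sulfide, which should stop at the sulfoxide and leave the geranyl alkenes alone; the sulfur centre is not controlled because sulfur is lost in step 6.

**Step 6**
Reactants: 10 (2S)-2-[4-(geranyloxy)phenyl]-5-(phenylsulfinyl)-2,3-dihydro-4H-pyran-4-one; 4 trans-1-methoxy-3-(trimethylsilyloxy)buta-1,3-diene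
Product: 14 (2S)-7-hydroxy-2-[4-(geranyloxy)phenyl]-2,3-dihydro-4H-chromen-4-one (target), via cycloadduct 11 (not isolated), via sulfinyl enone 12 (not isolated), via dienone tautomer 13 (not isolated)
Conditions: 4 (3 equiv), ZnBr2 (1 equiv), CH2Cl2, −20 °C→rt; TFA (cat.), 0 °C; aq. NaHCO3 wash; then PhMe, 50 °C
Reagents that add atoms: none
Why: ZnBr2 chelates the sulfinyl and C4 carbonyl oxygens of 10 and lowers the LUMO of the C5=C6 bond, so that in a normal-demand Diels–Alder reaction the nucleophilic CH2 terminus of 4 bonds to C6 (the future C8a, β to the carbonyl) and the methoxy-bearing terminus to C5 (the future C4a), giving cis-fused 11; a stepwise Mukaiyama–Michael addition and ring closure would converge on the same adduct. The closest known reaction type is the Diels–Alder reaction of α-sulfinyl enones and of 3-acceptor-substituted chromones with 1-methoxy-3-silyloxydienes, followed by sulfoxide elimination to a phenol. Ring A is closed by this intermolecular [4+2] cycloaddition, both new bonds (C4a–C5 and C8–C8a) being made in one operation across the C4a–C8a edge of the pyranone. The centres created at C4a, C5 and C8a and the sulfur centre are all destroyed on aromatization, so no new stereocentre has to be controlled and C2 is a spectator. Two selectivities are needed: regioselectivity (oxygen at C7, not C6), secured by the matched polarization of diene and dienophile, and the order of the eliminations, secured by treating the cold adduct with acid first, which ionizes the C5 methoxy group through the silyl enol ether and gives enone 12. In 12 the sulfoxide has a single syn β-hydrogen (C8a–H), so gentle warming should remove PhSOH only across C4a–C8a, O1 stays on C8a, and dienone 13 tautomerizes to the phenol.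

**Compound list**

1 | 4-hydroxybenzaldehyde | O=Cc1ccc(O)cc1 | starting material
2 | geranyl bromide, (2E)-1-bromo-3,7-dimethylocta-2,6-diene | CC(C)=CCC/C(C)=C/CBr | starting material
3 | 4-(geranyloxy)benzaldehyde | CC(C)=CCC/C(C)=C/COc1ccc(C=O)cc1 | intermediate
4 | trans-1-methoxy-3-(trimethylsilyloxy)buta-1,3-diene | CO/C=C/C(=C)O[Si](C)(C)C | starting material
5 | (1E,5S)-5-[4-(geranyloxy)phenyl]-1-methoxy-5-(trimethylsilyloxy)pent-1-en-3-one (silyl aldol adduct) | CC(C)=CCC/C(C)=C/COc1ccc([C@@H](O[Si](C)(C)C)CC(=O)/C=C/OC)cc1 | intermediate (not isolated)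
6 | (2S)-2-[4-(geranyloxy)phenyl]-2,3-dihydro-4H-pyran-4-one | CC(C)=CCC/C(C)=C/COc1ccc([C@@H]2CC(=O)C=CO2)cc1 | intermediate
7 | (2S)-2-[4-(geranyloxy)phenyl]-5-iodo-2,3-dihydro-4H-pyran-4-one | CC(C)=CCC/C(C)=C/COc1ccc([C@@H]2CC(=O)C(I)=CO2)cc1 | intermediate
8 | thiophenol | Sc1ccccc1 | starting material
9 | (2S)-2-[4-(geranyloxy)phenyl]-5-(phenylsulfanyl)-2,3-dihydro-4H-pyran-4-one | CC(C)=CCC/C(C)=C/COc1ccc([C@@H]2CC(=O)C(Sc3ccccc3)=CO2)cc1 | intermediate
10 | (2S)-2-[4-(geranyloxy)phenyl]-5-(phenylsulfinyl)-2,3-dihydro-4H-pyran-4-one, mixture of sulfur epimers | CC(C)=CCC/C(C)=C/COc1ccc([C@@H]2CC(=O)C(S(=O)c3ccccc3)=CO2)cc1 | intermediate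
11 | (2S)-2-[4-(geranyloxy)phenyl]-5-methoxy-4a-(phenylsulfinyl)-7-(trimethylsilyloxy)-2,3,4a,5,8,8a-hexahydro-4H-chromen-4-one, cis-fused, mixture at C4a, C5, C8a and sulfur | CC(C)=CCC/C(C)=C/COc1ccc([C@@H]2CC(=O)C3(S(=O)c4ccccc4)C(OC)C=C(O[Si](C)(C)C)CC3O2)cc1 | intermediate (not isolated)
12 | (2S)-2-[4-(geranyloxy)phenyl]-4a-(phenylsulfinyl)-2,3,8,8a-tetrahydro-4H-chromene-4,7(4aH)-dione | CC(C)=CCC/C(C)=C/COc1ccc([C@@H]2CC(=O)C3(S(=O)c4ccccc4)C=CC(=O)CC3O2)cc1 | intermediate (not isolated)
13 | (2S)-2-[4-(geranyloxy)phenyl]-2,3-dihydro-4H-chromene-4,7(8H)-dione (keto tautomer of the target) | CC(C)=CCC/C(C)=C/COc1ccc([C@@H]2CC(=O)C3=C(O2)CC(=O)C=C3)cc1 | intermediate (not isolated)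
14 | (2S)-7-hydroxy-2-[4-(geranyloxy)phenyl]-2,3-dihydro-4H-chromen-4-one, CNP0302343.1 | CC(C)=CCC/C(C)=C/COc1ccc([C@@H]2CC(=O)c3ccc(O)cc3O2)cc1 | target

**Step count**

Total steps: 6. Longest linear sequence: 6 (steps 1 to 6).

**Steps most likely to fail**

Step 6. Three processes may spoil it. The push–pull C5=C6 bond of 10 may be too poor a dienophile below the temperature at which the sulfoxide starts to eliminate. Elimination may then run towards C5, or O1 may be expelled from C8a, which opens ring C. The Lewis acid may also ionize the benzylic C2–O1 bond and erode the configuration at C2. The fallback gives up the benzannulation and sets C2 by rhodium-catalysed asymmetric conjugate arylation of a chromone, a known route to flavanones. It sets out from geranyl bromide 2, which alkylates 4-hydroxyphenylboronic acid (K2CO3, acetone) to give [4-(geranyloxy)phenyl]boronic acid F1. Commercial 7-hydroxy-4H-chromen-4-one is silylated (TBSCl, imidazole, DMF) to 7-(tert-butyldimethylsilyloxy)-4H-chromen-4-one F2. F1 is added to F2 with [Rh(OH)(cod)]2 and an electron-poor atropisomeric bisphosphine of the MeO-BIPHEP family (antipode chosen for 2S) in toluene/water at room temperature, which should give (2S)-7-(tert-butyldimethylsilyloxy)-2-[4-(geranyloxy)phenyl]-2,3-dihydro-4H-chromen-4-one F3. TBAF buffered with AcOH in THF at 0 °C removes the silyl group, and the sequence comes back to the route at target 14.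

Step 4. The thiolate may add to C6 and open the ring, prolonged contact with base at elevated temperature may erode C2 through reversible β-elimination of O1, and the thiol may add to the geranyl alkenes by a radical chain. The fallback brings sulfur in as an electrophile on a substrate without the geranyl alkenes and attaches the geranyl group afterwards under neutral conditions. It sets out from diene 4 and thiophenol 8. Commercial 4-(tert-butyldimethylsilyloxy)benzaldehyde and 4 under the conditions of step 2 should give, by way of (1E,5S)-5-[4-(tert-butyldimethylsilyloxy)phenyl]-1-methoxy-5-(trimethylsilyloxy)pent-1-en-3-one F4, (2S)-2-[4-(tert-butyldimethylsilyloxy)phenyl]-2,3-dihydro-4H-pyran-4-one F5. Benzenesulfenyl chloride F6, made from 8 and SO2Cl2, substitutes the nucleophilic C5 of F5 (CH2Cl2, −78 °C, then 2,6-lutidine) to give (2S)-2-[4-(tert-butyldimethylsilyloxy)phenyl]-5-(phenylsulfanyl)-2,3-dihydro-4H-pyran-4-one F7. HF·pyridine in THF frees (2S)-2-(4-hydroxyphenyl)-5-(phenylsulfanyl)-2,3-dihydro-4H-pyran-4-one F8. Mitsunobu etherification with geraniol (PPh3, DIAD, THF, 0 °C) should give sulfide 9, where the route is rejoined; this also bypasses step 3.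

Step 2. The electron-rich aldehyde may react slowly and with poor facial selectivity, and the acid used for ring closure may ionize the p-alkoxybenzylic C2–O bond (loss of enantiopurity) or attack the geranyl ether. The fallback is a hydrogen-bond-catalysed hetero-Diels–Alder reaction with an aminosiloxy diene, which needs neither a Lewis acid nor a Brønsted acid. It sets out from aldehyde 3: with commercial (E)-1-(dimethylamino)-3-(tert-butyldimethylsilyloxy)buta-1,3-diene and a 1-naphthyl TADDOL (antipode chosen for 2S) in toluene at −40 °C it should give (2S)-6-(dimethylamino)-4-(tert-butyldimethylsilyloxy)-2-[4-(geranyloxy)phenyl]-3,6-dihydro-2H-pyran F9. Acetyl chloride at −78 °C then expels the amine and the silyl group, and the sequence comes back to the route at dihydropyranone 6.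

**Further compounds**

F1 | step 6 | [4-(geranyloxy)phenyl]boronic acid | CC(C)=CCC/C(C)=C/COc1ccc(B(O)O)cc1
F2 | step 6 | 7-(tert-butyldimethylsilyloxy)-4H-chromen-4-one | O=c1ccoc2cc(O[Si](C)(C)C(C)(C)C)ccc12
F3 | step 6 | (2S)-7-(tert-butyldimethylsilyloxy)-2-[4-(geranyloxy)phenyl]-2,3-dihydro-4H-chromen-4-one | CC(C)=CCC/C(C)=C/COc1ccc([C@@H]2CC(=O)c3ccc(O[Si](C)(C)C(C)(C)C)cc3O2)cc1
F4 | step 4 | (1E,5S)-5-[4-(tert-butyldimethylsilyloxy)phenyl]-1-methoxy-5-(trimethylsilyloxy)pent-1-en-3-one | CC(C)(C)[Si](C)(C)Oc1ccc([C@@H](O[Si](C)(C)C)CC(=O)/C=C/OC)cc1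
F5 | step 4 | (2S)-2-[4-(tert-butyldimethylsilyloxy)phenyl]-2,3-dihydro-4H-pyran-4-one | CC(C)(C)[Si](C)(C)Oc1ccc([C@@H]2CC(=O)C=CO2)cc1
F6 | step 4 | benzenesulfenyl chloride | ClSc1ccccc1
F7 | step 4 | (2S)-2-[4-(tert-butyldimethylsilyloxy)phenyl]-5-(phenylsulfanyl)-2,3-dihydro-4H-pyran-4-one | CC(C)(C)[Si](C)(C)Oc1ccc([C@@H]2CC(=O)C(Sc3ccccc3)=CO2)cc1
F8 | step 4 | (2S)-2-(4-hydroxyphenyl)-5-(phenylsulfanyl)-2,3-dihydro-4H-pyran-4-one | Oc1ccc([C@@H]2CC(=O)C(Sc3ccccc3)=CO2)cc1
F9 | step 2 | (2S)-6-(dimethylamino)-4-(tert-butyldimethylsilyloxy)-2-[4-(geranyloxy)phenyl]-3,6-dihydro-2H-pyran | CC(C)=CCC/C(C)=C/COc1ccc([C@@H]2CC(O[Si](C)(C)C(C)(C)C)=CC(N(C)C)O2)cc1
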